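**Retrosynthetic overview**
1. 13 ⇒ 12: the five benzyl ethers are removed last, by hydrogenolysis.
2. 12 ⇒ 8 + 10: the ester is placed on O7, the only free phenol of boronate 8. Reductive C4–O cleavage then also releases O5.
3. 8 ⇒ 4 + 5 + 6: a three-component [3+3] annulation makes C4–C4a, O1–C2 and two B–O bonds in one flask. This closes pyran ring C and the O4/O5 dioxaborin ring together on purchased ring A.
4. 4 ⇒ 3 ⇒ 1 + 2: catalytic asymmetric epoxidation of the enal fixes C3 directly and C2 through later inversion. The enal comes from a Wittig reaction.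
5. Ring order: oxirane (step 2), then dioxaborin plus pyran C (step 3, oxirane consumed), then dioxaborin excised (step 5). The three benzene rings (A, B and the galloyl ring) are purchased.

Assumption: C4 in 7, 8 and 11 is carried as an epimer mixture and drawn without configuration because step 5 turns it into CH2; the facial sense in step 2 follows the standard shielding model for diarylprolinol silyl ethers, and both catalyst enantiomers are sold.

**Step 1**
Reactants: 1 3,4-bis(benzyloxy)benzaldehyde; 2 (triphenylphosphoranylidene)acetaldehyde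
Product: 3 (E)-3-[3,4-bis(benzyloxy)phenyl]prop-2-enal
Conditions: 2 (1.1 equiv), PhMe, 90 °C
Reagents that add atoms: none
Why: Wittig olefination with the stabilised formyl ylide is E-selective, stops at the enal when the ylide is kept near one equivalent, and leaves the benzyl ethers untouched.

**Step 2**
Reactants: 3 (E)-3-[3,4-bis(benzyloxy)phenyl]prop-2-enal
Product: 4 (2R,3S)-3-[3,4-bis(benzyloxy)phenyl]oxirane-2-carbaldehyde (trans)
Conditions: 35% aq H2O2 (1.3 equiv), (R)-2-{bis[3,5-bis(trifluoromethyl)phenyl](trimethylsilyloxy)methyl}pyrrolidine (10 mol %), CH2Cl2, rt; Et3N-washed silica plug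
Reagents that add atoms: hydrogen peroxide, OO
Why: In this Jørgensen iminium–enamine (Weitz–Scheffer-type) epoxidation the CAr2(OTMS) group of the (R)-catalyst blocks the Si face of Cβ in the E-iminium ion, so HOO– adds to the Re face and the enamine closes the trans-oxirane as (2R,3S), with roughly 95% ee and 9:1 dr expected by analogy with cinnamaldehyde, while the formyl group tempers the lability of the electron-rich aryl epoxide.

**Step 3**
Reactants: 4 (2R,3S)-3-[3,4-bis(benzyloxy)phenyl]oxirane-2-carbaldehyde; 5 phloroglucinol; 6 phenylboronic acid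
Product: 8 (2R,3S)-2-[3,4-bis(benzyloxy)phenyl]chromane-3,4,5,7-tetraol 4,5-O-phenylboronate (peri-fused pyran + 1,3,2-dioxaborin; 3-OH/7-OH free; C4 epimers), via epoxy-benzodioxaborin 7 (not isolated)
Conditions: 5 (1.2 equiv), 6 (1.05 equiv), EtCO2H (20 mol %), 4 Å MS, THF–PhMe 1:2, 40 °C; filter, triturate
Reagents that add atoms: none
Why: Proposed new method: the aryl boronate ArO–B(Ph)OH of 5 binds the very electrophilic epoxy-aldehyde and delivers it to the ortho carbon through a six-membered transition state, and dehydration closes dioxaborin 7 (closest known type: Nagata–Lau boronic-acid-templated ortho-hydroxyalkylation of phenols to 2-phenyl-4H-1,3,2-benzodioxaborins); the second ortho-OH then opens the boron/acid-activated p-alkoxybenzylic oxirane 6-endo at the benzylic carbon (closest known type: acid-mediated cyclisation of 2-(3-aryloxiranylmethyl)phenols to 2,3-trans-flavan-3-ols), so C3 keeps the epoxide C–O bond (3S), C2 is set by inversion (2R, and a looser SN1-like opening also prefers 2,3-trans), and tying O4 to O5 restrains C4 ionisation and leaves O7 as the only free phenol.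

**Step 4**
Reactants: 9 3,4,5-tris(benzyloxy)benzoic acid
Product: 10 3,4,5-tris(benzyloxy)benzoyl chloride
Conditions: (COCl)2 (1.3 equiv), DMF (cat.), CH2Cl2, 0 °C to rt; concentrate
Reagents that add atoms: oxalyl chloride, O=C(Cl)C(=O)Cl
Why: DMF-catalysed (Vilsmeier-type) acid chloride formation is clean for this acid, and all by-products are gases.

**Step 5**
Reactants: 8 (2R,3S)-2-[3,4-bis(benzyloxy)phenyl]chromane-3,4,5,7-tetraol 4,5-O-phenylboronate; 10 3,4,5-tris(benzyloxy)benzoyl chloride
Product: 12 (2R,3S)-2-[3,4-bis(benzyloxy)phenyl]-3,5-dihydroxychroman-7-yl 3,4,5-tris(benzyloxy)benzoate, via 7-O-aroyl boronate 11 (not isolated)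
Conditions: 10 (1.05 equiv), Et3N (1.3 equiv), CH2Cl2, –20 °C; then Et3SiH (3 equiv), TFA (10% v/v), –20 to 0 °C; aq NaHCO3
Reagents that add atoms: none
Why: The 7-phenoxide is the only phenolic nucleophile and outcompetes the hindered secondary 3-OH for the aroyl chloride without DMAP (Einhorn-type O-acylation); dilute TFA then ionises only the doubly O-activated C4–O(B) bond to an o-quinone-methide-type cation that Et3SiH reduces (Kursanov–Parnes ionic hydrogenation, the silane counterpart of the known hydride/Lewis-acid reduction of benzodioxaborins to o-alkylphenols), which erases C4, frees 5-OH on work-up and leaves C2 and C3 untouched.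

**Step 6**
Reactants: 12 (2R,3S)-2-[3,4-bis(benzyloxy)phenyl]-3,5-dihydroxychroman-7-yl 3,4,5-tris(benzyloxy)benzoate
Product: 13 target
Conditions: H2 (1 atm), 20% Pd(OH)2/C, THF–EtOAc, rt
Reagents that add atoms: none
Why: Catalytic hydrogenolysis removes all five O-benzyl groups, while the cyclic O1–C2 ether, the aryl ester (no alcohol solvent) and both stereocentres survive, as in the standard debenzylation of catechin gallates.

**Compound list**
1 | 3,4-bis(benzyloxy)benzaldehyde | O=Cc1ccc(OCc2ccccc2)c(OCc2ccccc2)c1 | starting material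
2 | (triphenylphosphoranylidene)acetaldehyde | O=CC=P(c1ccccc1)(c1ccccc1)c1ccccc1 | starting material
3 | (E)-3-[3,4-bis(benzyloxy)phenyl]prop-2-enal | O=C/C=C/c1ccc(OCc2ccccc2)c(OCc2ccccc2)c1 | intermediate
4 | (2R,3S)-3-[3,4-bis(benzyloxy)phenyl]oxirane-2-carbaldehyde | O=C[C@@H]1O[C@H]1c1ccc(OCc2ccccc2)c(OCc2ccccc2)c1 | intermediate
5 | phloroglucinol (benzene-1,3,5-triol) | Oc1cc(O)cc(O)c1 | starting material
6 | phenylboronic acid | OB(O)c1ccccc1 | starting material
7 | 4-[(2S,3S)-3-[3,4-bis(benzyloxy)phenyl]oxiran-2-yl]-2-phenyl-4H-1,3,2-benzodioxaborinine-5,7-diol (C4 epimers; not isolated) | Oc1cc(O)c2c(c1)OB(c1ccccc1)OC2[C@@H]1O[C@H]1c1ccc(OCc2ccccc2)c(OCc2ccccc2)c1 | intermediate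
8 | (2R,3S)-2-[3,4-bis(benzyloxy)phenyl]chromane-3,4,5,7-tetraol 4,5-O-cyclic phenylboronate (B bridges O4 and O5; 3-OH and 7-OH free; C4 epimers) | Oc1cc2c3c(c1)O[C@H](c1ccc(OCc4ccccc4)c(OCc4ccccc4)c1)[C@@H](O)C3OB(c1ccccc1)O2 | intermediate
9 | 3,4,5-tris(benzyloxy)benzoic acid | OC(=O)c1cc(OCc2ccccc2)c(OCc2ccccc2)c(OCc2ccccc2)c1 | starting material
10 | 3,4,5-tris(benzyloxy)benzoyl chloride | ClC(=O)c1cc(OCc2ccccc2)c(OCc2ccccc2)c(OCc2ccccc2)c1 | intermediate
11 | 7-O-[3,4,5-tris(benzyloxy)benzoyl] derivative of boronate 8 (C4 epimers; not isolated) | O=C(Oc1cc2c3c(c1)O[C@H](c1ccc(OCc4ccccc4)c(OCc4ccccc4)c1)[C@@H](O)C3OB(c1ccccc1)O2)c1cc(OCc2ccccc2)c(OCc2ccccc2)c(OCc2ccccc2)c1 | intermediate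
12 | (2R,3S)-2-[3,4-bis(benzyloxy)phenyl]-3,5-dihydroxychroman-7-yl 3,4,5-tris(benzyloxy)benzoate | O=C(Oc1cc(O)c2c(c1)O[C@H](c1ccc(OCc3ccccc3)c(OCc3ccccc3)c1)[C@@H](O)C2)c1cc(OCc2ccccc2)c(OCc2ccccc2)c(OCc2ccccc2)c1 | intermediate
13 | target | O=C(Oc1cc(O)c2c(c1)O[C@H](c1ccc(O)c(O)c1)[C@@H](O)C2)c1cc(O)c(O)c(O)c1 | target

**Step count**
Total step count: 6.
Longest linear sequence: 5 steps (1 → 3 → 4 → 8 → 12 → 13).

**Steps most likely to fail**

Step 3 is the riskiest. Phloroglucinol or the A ring of 8 may attack the benzylic epoxide carbon or an ionised C4, giving 4-aryl adducts and oligomers. In a 3,4-cis epimer the boronate may also slip to O3/O4. The fallback sets out from 5 and 10 and comes back at 11. It tames the nucleophile and reverses the order of events. Excess 5 is monoacylated with 10 (Et3N, THF, 0 °C; surplus 5 is washed out with water) to give 3,5-dihydroxyphenyl 3,4,5-tris(benzyloxy)benzoate F1. This resorcinol is then submitted to the boronic-acid annulation with 4 and 6. Resorcinols substituted at C5 condense with aldehydes at the carbon between the two hydroxyls, as olivetol does with citral. Only that adduct has the two ortho-OH groups that the two ring closures need, so 11 forms directly. The acyl group lowers A-ring nucleophilicity and no selective acylation is required. The route resumes with the silane/TFA half of step 5.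

Step 5 comes next. The 3-OH may be partly acylated. More seriously, TFA/silane may reductively open the O1–C2 bond of the p-alkoxyaryl chroman. The fallback sets out from 11, isolated this time after the acylation, and comes back at 13. Ionic reduction is replaced by catalytic hydrogenolysis. Boron is transesterified off with pinacol (THF, rt) to give (2R,3S)-2-[3,4-bis(benzyloxy)phenyl]-3,4,5-trihydroxychroman-7-yl 3,4,5-tris(benzyloxy)benzoate F2. A single hydrogenolysis (H2, Pd(OH)2/C, THF with 5% AcOH) then cleaves the doubly O-activated benzylic C4–OH together with the five benzyl ethers. This is the leucocyanidin-to-catechin type of reduction.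

Step 2 is third. The electron-rich enal forms a sluggish iminium ion, and the product epoxide may rearrange or hydrate. The fallback sets out from 3 and comes back at 4. It moves the asymmetric step to the allylic alcohol. Luche reduction (NaBH4, CeCl3, MeOH) gives (E)-3-[3,4-bis(benzyloxy)phenyl]prop-2-en-1-ol F3. Sharpless asymmetric epoxidation (Ti(OiPr)4, L-(+)-DET, TBHP, 4 Å MS, CH2Cl2, –20 °C) gives [(2S,3S)-3-[3,4-bis(benzyloxy)phenyl]oxiran-2-yl]methanol F4. The absolute sense here is secured by the reliable Sharpless mnemonic. Parikh–Doering oxidation (SO3·py, DMSO, Et3N) then returns 4.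

**Further compounds**
F1 | step 3 | 3,5-dihydroxyphenyl 3,4,5-tris(benzyloxy)benzoate | O=C(Oc1cc(O)cc(O)c1)c1cc(OCc2ccccc2)c(OCc2ccccc2)c(OCc2ccccc2)c1
F2 | step 5 | (2R,3S)-2-[3,4-bis(benzyloxy)phenyl]-3,4,5-trihydroxychroman-7-yl 3,4,5-tris(benzyloxy)benzoate (C4 epimers) | O=C(Oc1cc(O)c2c(c1)O[C@H](c1ccc(OCc3ccccc3)c(OCc3ccccc3)c1)[C@@H](O)C2O)c1cc(OCc2ccccc2)c(OCc2ccccc2)c(OCc2ccccc2)c1
F3 | step 2 | (E)-3-[3,4-bis(benzyloxy)phenyl]prop-2-en-1-ol | OC/C=C/c1ccc(OCc2ccccc2)c(OCc2ccccc2)c1
F4 | step 2 | [(2S,3S)-3-[3,4-bis(benzyloxy)phenyl]oxiran-2-yl]methanol | OC[C@@H]1O[C@H]1c1ccc(OCc2ccccc2)c(OCc2ccccc2)c1
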